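**Retrosynthetic overview**

1. The target is released from its bis(cinchona alkaloid) salt. Both five-membered hemiketal rings and both stereocentres come from an open bis(1-arylpropane-1,2-dione) by twofold phenol-to-ketone ring closure (ring–chain tautomerism, as in the presumed biosynthesis), driven to (2R,2'R) by crystallisation.
2. The bis(1,2-dione) comes from a biaryl bis(propiophenone) by twofold oxidation of the α-CH2 groups.
3. The biaryl comes from oxidative phenol C–C coupling of 1-(4,6-dihydroxy-2,3-dimethoxyphenyl)propan-1-one at its only free ring carbon, so the biaryl bond is made before the heterocycles, not after.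
4. The propiophenone comes from 4,5-dimethoxybenzene-1,3-diol and propanenitrile (Hoesch); the diol comes from 3-hydroxy-4,5-dimethoxybenzaldehyde (Dakin).
5. Ring order: both benzene rings are bought, then the biaryl bond is formed, then the two furanone rings are closed together in one operation.

Assumption: the biaryl axis is not defined in the target SMILES and is left uncontrolled; C-2 and C-2' are hemiketal carbons that epimerise by ring–chain tautomerism, so they are fixed last, in a crystal, and the alkaloid is chosen to give the least soluble salt with the (2R,2'R) isomer.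

**Route**

Step 1
Reactants: 1 3-hydroxy-4,5-dimethoxybenzaldehyde
Product: 3 4,5-dimethoxybenzene-1,3-diol, via aryl formate 2 (not isolated)
Conditions: 30% aq. H2O2 (1.2 equiv), H2SO4 (cat.), MeOH, rt, N2
Reagents that add atoms: hydrogen peroxide, OO
Why: Acid-catalysed Dakin (Baeyer–Villiger-type) oxidation, in which the electron-rich para-methoxy aryl group migrates to give formate 2 that is methanolysed in situ, as in the standard preparation of 3,4,5-trimethoxyphenol; no stereocentre is formed.

Step 2
Reactants: 3 4,5-dimethoxybenzene-1,3-diol; 4 propanenitrile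
Product: 6 1-(4,6-dihydroxy-2,3-dimethoxyphenyl)propan-1-one, via ketiminium chloride 5 (not isolated)
Conditions: EtCN, ZnCl2, HCl (g), Et2O, 0 °C to rt; then H2O, 100 °C
Reagents that add atoms: propanenitrile (4), CCC#N; water, O
Why: Houben–Hoesch acylation, in which the nitrilium electrophile C-acylates the phloroglucinol-type ring ortho to one hydroxyl and para to the other (the usual site in orcinol and phloroglucinol monomethyl ether) without O-acylation, and hydrolysis of 5 gives the ketone; no stereocentre is formed.

Step 3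
Reactants: 6 1-(4,6-dihydroxy-2,3-dimethoxyphenyl)propan-1-one (two molecules)
Product: 7 1,1'-(2,2',6,6'-tetrahydroxy-4,4',5,5'-tetramethoxy-[1,1'-biphenyl]-3,3'-diyl)bis(propan-1-one)
Conditions: (t-BuO)2 (1.0 equiv), PhCl, 130 °C, Ar, sealed tube
Reagents that add atoms: none
Why: Oxidative phenol coupling, in which tert-butoxyl radicals abstract the phenolic hydrogen and the aryloxyl radical dimerises C–C at its only unsubstituted ring carbon and re-aromatises, on the pattern of peroxide-mediated couplings of hydroxycoumarins and hydroxycarbazoles; the new axis is not controlled and no stereocentre is formed.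

Step 4
Reactants: 7 1,1'-(2,2',6,6'-tetrahydroxy-4,4',5,5'-tetramethoxy-[1,1'-biphenyl]-3,3'-diyl)bis(propan-1-one); 8 quinidine or quinine
Product: 11 bis(alkaloid) 6,6'-bis(phenolate) salt of the (2R,2'R)-bis-hemiketal, via bis(1,2-dione) 9 (not isolated), via bis-hemiketal epimer mixture 10 (not isolated)
Conditions: SeO2 (2.4 equiv), 1,4-dioxane/H2O (30:1), 100 °C; filter (Celite), evaporate; then quinidine or quinine (2.05 equiv, whichever gives the drawn configuration), MeCN/H2O (98:2), slurry at 45 °C for 48 h, cool to 5 °C, filter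
Reagents that add atoms: selenium dioxide, O=[Se]=O; quinidine or quinine (8), COC1=CC2=C(C=CN=C2C=C1)C(C3CC4CCN3CC4C=C)O
Why: Proposed new method: a twofold Riley oxidation turns both CH2 groups into ketones, each 1,2-dione is trapped at once by its ortho phenol in a 5-exo-trig hemiketalisation (the ring–chain tautomerism by which such hemiketals arise in nature, which also shields the methyl group from over-oxidation), and because this closure is reversible under the basic alkaloid the C-2/C-2' stereoisomers interconvert through 9 while the least soluble bis(alkaloid) salt of the (2R,2'R) isomer crystallises, so both stereocentres are set by crystallisation-induced asymmetric transformation; the closest known reaction types are the SeO2 oxidation of propiophenones to 1-arylpropane-1,2-diones, the epimerisation of 2-alkyl-2-hydroxybenzofuran-3-ones (auronols) and dynamic diastereomeric-salt resolutions of configurationally labile acids with cinchona bases.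

Step 5
Reactants: 11 bis(alkaloid) 6,6'-bis(phenolate) salt of the (2R,2'R)-bis-hemiketal
Product: 12 (2R,2'R)-2,2',6,6'-tetrahydroxy-4,4',5,5'-tetramethoxy-2,2'-dimethyl-[7,7'-bibenzofuran]-3,3'(2H,2'H)-dione
Conditions: EtOAc / aq. citric acid (pH 3), 0 °C; dry (Na2SO4), evaporate below 20 °C, store as solid at −20 °C
Reagents that add atoms: none
Why: Acid–base partition (salt break) at pH 3 and 0 °C, where the quinuclidine nitrogen is protonated, the phenols are not and ring–chain tautomerism is slowest, so C-2 and C-2' are not touched and the product is kept as a solid.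

**Compound list**

1 | 3-hydroxy-4,5-dimethoxybenzaldehyde | COc1cc(C=O)cc(O)c1OC | starting material
2 | 3-hydroxy-4,5-dimethoxyphenyl formate | COc1cc(OC=O)cc(O)c1OC | intermediate
3 | 4,5-dimethoxybenzene-1,3-diol | COc1cc(O)cc(O)c1OC | intermediate
4 | propanenitrile | CCC#N | starting material
5 | 1-(4,6-dihydroxy-2,3-dimethoxyphenyl)propan-1-iminium chloride | CCC(=[NH2+])c1c(O)cc(O)c(OC)c1OC.[Cl-] | intermediate
6 | 1-(4,6-dihydroxy-2,3-dimethoxyphenyl)propan-1-one | CCC(=O)c1c(O)cc(O)c(OC)c1OC | intermediate
7 | 1,1'-(2,2',6,6'-tetrahydroxy-4,4',5,5'-tetramethoxy-[1,1'-biphenyl]-3,3'-diyl)bis(propan-1-one), axis not controlled | CCC(=O)c1c(O)c(-c2c(O)c(OC)c(OC)c(C(=O)CC)c2O)c(O)c(OC)c1OC | intermediate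
8 | quinidine or quinine (configuration of the alkaloid not drawn in any SMILES) | COC1=CC2=C(C=CN=C2C=C1)C(C3CC4CCN3CC4C=C)O | starting material
9 | 1,1'-(2,2',6,6'-tetrahydroxy-4,4',5,5'-tetramethoxy-[1,1'-biphenyl]-3,3'-diyl)bis(propane-1,2-dione) | CC(=O)C(=O)c1c(O)c(-c2c(O)c(OC)c(OC)c(C(=O)C(C)=O)c2O)c(O)c(OC)c1OC | intermediate
10 | 2,2',6,6'-tetrahydroxy-4,4',5,5'-tetramethoxy-2,2'-dimethyl-[7,7'-bibenzofuran]-3,3'(2H,2'H)-dione, interconverting mixture of the (2R,2'R), (2S,2'S) and (2R,2'S) forms | COc1c(O)c(-c2c(O)c(OC)c(OC)c3c2OC(C)(O)C3=O)c2c(c1OC)C(=O)C(C)(O)O2 | intermediate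
11 | bis(quinidinium) or bis(quininium) (2R,2'R)-2,2'-dihydroxy-4,4',5,5'-tetramethoxy-2,2'-dimethyl-3,3'-dioxo-2,2',3,3'-tetrahydro-[7,7'-bibenzofuran]-6,6'-bis(olate) | COc1c([O-])c(-c2c([O-])c(OC)c(OC)c3c2O[C@@](C)(O)C3=O)c2c(c1OC)C(=O)[C@](C)(O)O2.COC1=CC2=C(C=CN=C2C=C1)C(C3CC4CC[NH+]3CC4C=C)O.COC1=CC2=C(C=CN=C2C=C1)C(C3CC4CC[NH+]3CC4C=C)O | intermediate
12 | (2R,2'R)-2,2',6,6'-tetrahydroxy-4,4',5,5'-tetramethoxy-2,2'-dimethyl-[7,7'-bibenzofuran]-3,3'(2H,2'H)-dione | COc1c(O)c(-c2c(O)c(OC)c(OC)c3c2O[C@@](C)(O)C3=O)c2c(c1OC)C(=O)[C@](C)(O)O2 | target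

**Step count and risks**

Total step count: 5. Longest linear sequence: 5 steps (1 → 3 → 6 → 7 → 11 → 12).

The three steps most likely to fail:

Step 4. SeO2 may attack the electron-rich tetraphenol, or the (2R,2'R) salt may not crystallise. The fallback sets out from 7 and replaces both the oxidant and the crystallisation by a catalyst-controlled hydroxylation. CuBr2 in EtOAc/CHCl3 at reflux α-brominates both ketones to 1,1'-(2,2',6,6'-tetrahydroxy-4,4',5,5'-tetramethoxy-[1,1'-biphenyl]-3,3'-diyl)bis(2-bromopropan-1-one) F5. K2CO3 in acetone then closes both rings by intramolecular phenoxide O-alkylation to 6,6'-dihydroxy-4,4',5,5'-tetramethoxy-2,2'-dimethyl-[7,7'-bibenzofuran]-3,3'(2H,2'H)-dione F6, whose C-2 epimers do not matter because they enolise. A twofold enantioselective α-hydroxylation of the enol under chiral Brønsted-acid (enol) catalysis follows, using 3,3'-bis(2,4,6-triisopropylphenyl)-1,1'-binaphthyl-2,2'-diyl hydrogen phosphate, nitrosobenzene as oxygen source, toluene, 0 °C. The catalyst enantiomer that delivers R is fixed by a test on the monomer, and the product is crystallised directly from the cold mixture. This comes back to the route at 12.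

Step 3. The coupling must form a biaryl with four ortho substituents and competes with C–O coupling and over-oxidation. The fallback sets out from 6 and reverses the order of events. SeO2 in wet dioxane gives the monomeric hemiketal rac-2,6-dihydroxy-4,5-dimethoxy-2-methylbenzofuran-3(2H)-one F4, which has a single free phenol and a single free ring carbon (C-7). FeCl3 on silica gel in CH2Cl2 dimerises it there. This comes back to the route at 10, which is taken into the salt crystallisation of step 4.

Step 2. The Hoesch acylation could go to the carbon between the two hydroxyls of 3 instead of the one next to the methoxy group. The fallback sets out from 3 and builds the biaryl first, so that only the wanted carbons remain free. MOMCl/i-Pr2NEt gives 1,5-bis(methoxymethoxy)-2,3-dimethoxybenzene F1. n-BuLi in THF at 0 °C lithiates between the two MOM ethers, and CuCl2 couples the aryllithium oxidatively to 2,2',6,6'-tetrakis(methoxymethoxy)-3,3',4,4'-tetramethoxy-1,1'-biphenyl F2. HCl in MeOH frees 3,3',4,4'-tetramethoxy-[1,1'-biphenyl]-2,2',6,6'-tetraol F3. A twofold Hoesch reaction (EtCN, ZnCl2, HCl; then H2O, 100 °C) acylates the one remaining carbon of each ring. This comes back to the route at 7 and also bypasses step 3.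

**Further compounds**

F1 | step 2 | 1,5-bis(methoxymethoxy)-2,3-dimethoxybenzene | COCOc1cc(OC)c(OC)c(OCOC)c1
F2 | step 2 | 2,2',6,6'-tetrakis(methoxymethoxy)-3,3',4,4'-tetramethoxy-1,1'-biphenyl | COCOc1cc(OC)c(OC)c(OCOC)c1-c1c(OCOC)cc(OC)c(OC)c1OCOC
F3 | step 2 | 3,3',4,4'-tetramethoxy-[1,1'-biphenyl]-2,2',6,6'-tetraol | COc1cc(O)c(-c2c(O)cc(OC)c(OC)c2O)c(O)c1OC
F4 | step 3 | rac-2,6-dihydroxy-4,5-dimethoxy-2-methylbenzofuran-3(2H)-one | COc1c(O)cc2c(c1OC)C(=O)C(C)(O)O2
F5 | step 4 | 1,1'-(2,2',6,6'-tetrahydroxy-4,4',5,5'-tetramethoxy-[1,1'-biphenyl]-3,3'-diyl)bis(2-bromopropan-1-one), mixture of diastereomers | CC(Br)C(=O)c1c(O)c(-c2c(O)c(OC)c(OC)c(C(=O)C(C)Br)c2O)c(O)c(OC)c1OC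
F6 | step 4 | 6,6'-dihydroxy-4,4',5,5'-tetramethoxy-2,2'-dimethyl-[7,7'-bibenzofuran]-3,3'(2H,2'H)-dione, mixture of C-2 epimers | COc1c(O)c(-c2c(O)c(OC)c(OC)c3c2OC(C)C3=O)c2c(c1OC)C(=O)C(C)O2
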